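The readings stem from a simulated flask with constants of no real substance.

all flasks: E 0.017 M

| charge | Z | remark | time |
|---|---|---|---|
| Tuesday's | 0.038 M | run made earlier |  |
| Wednesday's | 0.38 M | run made earlier |  |
| blue | 0.310 M |  | 12 min |
| green | 0.100 M |  | 12 min |
| teal | 0.0340 M |  | 12 min |

| run | time / min | E / % | J / % | G / % | X / % |
|---|---|---|---|---|---|
| Tuesday's | 0.417 | 94 | 5 | 3 | 2 |
| Tuesday's | 1.33 | 88 | 8 | 0 | 7 |
| Tuesday's | 2.00 | 82 | 10 | 3 | 5 |
| Tuesday's | 3.00 | 75 | 12 | 2 | 9 |
| Tuesday's | 5.00 | 67 | 20 | 1 | 8 |
| Tuesday's | 6.00 | 66 | 24 | 2 | 14 |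
| Wednesday's | 0.417 | 65 | 23 | 0 | 11 |
| Wednesday's | 1.33 | 35 | 39 | 13 | 18 |
| Wednesday's | 2.00 | 26 | 38 | 24 | 17 |
| Wednesday's | 3.00 | 17 | 38 | 27 | 16 |
| Wednesday's | 5.00 | 9 | 38 | 38 | 12 |
| Wednesday's | 6.00 | 10 | 36 | 37 | 11 |

(readings scatter by 2 percentage points)

* which of these there is most of at the end, counted by the E in it, blue (E / X / J / G)
* which of these there is most of at the end, counted by the E in it, green (E / X / J / G)
* which of these there is most of at the end, counted by the E in it, teal (E / X / J / G)
* final amount of the leader among these, as a percentage of the E charged, in blue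
* final amount of the leader among these, as a percentage of the E charged, in green
* final amount of the leader among these, as a percentage of the E charged, in teal

- on the list of suspects stand: Z + J -> G + L; E + Z -> X + L; Z -> Q; E + Z <-> J + L; Z + X -> G + L; 2 Z -> D

- Clock these flasks in dose, a dimensionless unit: E falls at the pseudo-first-order rate k[Z], dose is k times the time integral of [Z], and it equals minus the log of the fraction of E left, so Wednesday's run had reached 2.30 by 6.00 min.
- Each forward step on the list that touches E, J or X takes one Z, so equal dose should mean equal composition, and the readings agree: Tuesday's run at 6.00 min shows E 66% and J 24%, while Wednesday's at 0.417 min shows E 65% and J 23%, on about ten times the [Z]. Wednesday's run thus serves as a table of composition against dose.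
- My chain starts from Wednesday's first reading, which gives k = 2.72 L mol⁻¹ min⁻¹.
- Next, take mean [Z] over its charge as one over (one plus λt over two), after adding back the mean draw of Z by reaction. The two runs then give λ = 0.113 min⁻¹ and 0.518 min⁻¹, so λ = a + b[Z] with a = 0.0683 min⁻¹ and b = 1.18 L mol⁻¹ min⁻¹.
- The weak link is teal, whose Z charge is twice its E: without the draw its dose is 0.672, but with the draw it is 0.536, so I expect E 58.5%, the leader, since J stood at 23% at a comparable dose.
- Green reaches 1.32, which matches Wednesday's reading at 2.00 min, so J leads at 38%.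
- Blue reaches 2.54, just past Wednesday's tie of J and G, so G leads, and extending G's climb gives me 40.2%.
- The forecast names the same leaders, with the same amount as mine in green and other amounts in blue and teal: G 46% (39% to 53%) in blue, J 38% (33% to 43%) in green, E 61% (54% to 69%) in teal, and of blue it says: “This is a narrow lead for G, since Wednesday's J and G are tied at s ≈ 2.4”.
- The flasks give G 49.6% in blue, J 38.1% in green and E 56.5% in teal, so the forecast stands on every line.

    Z + J → G + L (k = 0.0130 L mol⁻¹ s⁻¹)
    E + Z → X + L (k = 0.0170 L mol⁻¹ s⁻¹)
    Z → Q (k = 0.00110 s⁻¹)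
    E + Z ⇌ J + L (K = 8.40, k = 0.0310 L mol⁻¹ s⁻¹)
    Z + X → G + L (k = 0.0270 L mol⁻¹ s⁻¹)
    2 Z → D (k = 0.0110 L mol⁻¹ s⁻¹)

- Blue's remaining E means a dose of 2.84, beyond Wednesday's 2.30, and there G leads. In blue the pairing of Z into D runs 6.2 times as fast as Z's lone decay into Q at the start, but 0.57 times at the asked time, the two terms of λ changing places.
- A neighbour of blue charged with 0.12 M of Z, read at the same time, gets a reckoned dose of 1.50, short of 2.30, so J should lead with E near 22.3%. Computed, J leads at 38.7%, with E 20.3%.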